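**Plan**
1. Retrosynthetic cuts: (a) C2=C3 and the free C4–OH go back to a 1,3-dioxolane fused at C3/C4 of a C1 ketone (reverse E1cB). (b) C1=O goes back to a C1(OH)–CH2OH glycol. (c) The side chain is cut at the C9′–C10′ CH2–CH2 bond. (d) C5–C1′ goes back to a C5 ketone.
2. Forward: no ring is built, because C1–C6 of (−)-quinic acid become C1–C6 of the target. A non-8-enyl Grignard reagent puts C1′–C9′ on C5, (E)-oct-5-enyl bromide adds C10′–C17′ at C9′, and three mild steps unmask the ring.
3. Enabling feature: C9′ and C10′ lie in the unbranched (CH2)13 tether. At the union the head is a saturated cyclohexane cis-fused to the dioxolane, with no C=O and no ring C=C, so its C8′=C9′ vinyl group is the only site for hydroboration. A direct sp3–sp3 coupling avoids any olefination or hydrogenation that would endanger C14′=C15′ or the enone.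
4. Stereochemistry: C4 (R) is C4 of quinic acid, carried through unchanged. C5 (S) comes from addition to the C5 ketone on the face opposite the dioxolane ring. The E alkene comes from Na/NH3 reduction of an alkyne. The C1 and C3 stereocentres of quinic acid are consumed.

Key step: step 9

Remark on the chemistry: ring atoms are numbered as in the target (C1 = C=O, C4 = CHOH, C5 = C(OH)R), which coincides with quinic acid numbering, and the chain is C1′–C17′. β is the ring face that carries C4–O. Natural (−)-quinic acid is taken as the (3R,5R) compound with C1–OH, C3–OH and C4–OH β, and with CO2H and C5–OH α.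

**Step 1**
Reactants: 1 hex-5-yn-1-ol
Product: 3 oct-5-yn-1-ol, via dilithio hex-5-yn-1-olate 2 (not isolated)
Conditions: n-BuLi (2.1 equiv), THF–DMPU, −78 to 0 °C; EtI (1.05 equiv), 0 °C to rt
Reagents that add atoms: iodoethane, CCI; n-butyllithium, [Li]CCCC (lithium of intermediate 2 only)
Why: Double deprotonation gives 2, whose acetylide carbon is far more nucleophilic toward a primary iodide than the lithium alkoxide, so one equivalent of EtI should give C-ethylation only (acetylide alkylation).

**Step 2**
Reactants: 3 oct-5-yn-1-ol
Product: 4 (E)-oct-5-en-1-ol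
Conditions: Na, NH3(l)–THF, −33 °C; solid NH4Cl
Reagents that add atoms: none
Why: Dissolving-metal reduction of an internal alkyne runs through the trans vinyl radical and anion and should give the E alkene, the alkoxide being inert.

**Step 3**
Reactants: 4 (E)-oct-5-en-1-ol
Product: 5 (E)-8-bromooct-3-ene
Conditions: CBr4, PPh3, CH2Cl2, 0 °C
Reagents that add atoms: carbon tetrabromide, BrC(Br)(Br)Br
Why: In the Appel reaction bromide displaces the alkoxyphosphonium ion by SN2 under neutral conditions, which leaves the position and geometry of the alkene untouched.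

**Step 4**
Reactants: 6 (−)-quinic acid
Product: 7 3,4-O-isopropylidene-1,5-quinide (C1 carboxyl lactonised onto C5–O on the α face; acetonide on the β C3/C4 diol; free β C1–OH)
Conditions: Me2C(OMe)2, p-TsOH (cat.), acetone, reflux
Reagents that add atoms: 2,2-dimethoxypropane, COC(C)(C)OC
Why: Acid-catalysed acetalisation takes the only cis-vicinal diol (C3/C4) while the carboxyl lactonises onto the syn C5–OH, a standard one-pot protection of quinic acid that keeps all stereocentres.

**Step 5**
Reactants: 7 3,4-O-isopropylidene-1,5-quinide
Product: 8 1-(hydroxymethyl)-3,4-O-isopropylidenecyclohexane-1,3,4,5-tetraol (C1–OH, C3–O, C4–O β; CH2OH and C5–OH α)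
Conditions: NaBH4, EtOH, 0 °C to rt
Reagents that add atoms: none
Why: The strained α-hydroxy lactone is activated enough for borohydride reduction, which frees C5–OH and creates the C1(OH)–CH2OH glycol that stores the future C1 ketone.

**Step 6**
Reactants: 8 triol
Product: 9 primary TBS ether of 8 (C1–CH2OTBS; C1–OH and C5–OH free)
Conditions: TBSCl (1.05 equiv), imidazole, CH2Cl2–DMF, 0 °C
Reagents that add atoms: tert-butyldimethylsilyl chloride, CC(C)(C)[Si](C)(C)Cl
Why: Silylation is sterically selective, so the primary OH should react well before the secondary C5–OH next to the dioxolane and the tertiary C1–OH.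

**Step 7**
Reactants: 9 primary TBS ether
Product: 10 C5 ketone, (1S,3R,4R)-1-(TBSO-methyl)-1-hydroxy-3,4-(isopropylidenedioxy)cyclohexan-5-one
Conditions: TPAP (5 mol %), NMO, 4 Å MS, CH2Cl2, rt
Reagents that add atoms: none
Why: Ley–Griffith oxidation acts on the only oxidisable alcohol under neutral anhydrous conditions, so the β-hydroxy ketone should not dehydrate, and the cis ring fusion holds C4.

**Step 8**
Reactants: 10 C5 ketone; 11 9-bromonon-1-ene
Product: 13 (1S,3R,4R,5S)-1-(TBSO-methyl)-3,4-O-isopropylidene-5-(non-8-enyl)cyclohexane-1,3,4,5-tetraol (C5–OH β, cis to C4–O), via non-8-enylmagnesium bromide 12 (not isolated)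
Conditions: 11, Mg, THF, rt; then 10, LaCl3·2LiCl (1 equiv), 12 (3 equiv), THF, −40 to 0 °C; aq NH4Cl
Reagents that add atoms: magnesium, [Mg] (in intermediate 12 only)
Why: In this lanthanide-promoted Grignard 1,2-addition the first equivalent turns C1–OH into an alkoxide that cannot leave, the Lewis acid suppresses enolisation, and the nucleophile approaches equatorially from the α face, away from the dioxolane ring and the axial C1–O and C3–O, which sets C5 as S with its OH cis to C4–O.

**Step 9**
Reactants: 13 non-8-enyl head; 5 (E)-8-bromooct-3-ene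
Product: 15 (1S,3R,4R,5S)-1-(TBSO-methyl)-3,4-O-isopropylidene-5-[(E)-heptadec-14-enyl]cyclohexane-1,3,4,5-tetraol, via B-alkyl-9-BBN borane 14 (not isolated)
Conditions: 9-BBN (1.05 equiv), THF, rt; then K3PO4·H2O, Pd(OAc)2 (5 mol %), PCy3 (10 mol %), 5 (1.3 equiv), THF, rt
Reagents that add atoms: 9-borabicyclo[3.3.1]nonane, B1C2CCCC1CCC2 (boron unit of intermediate 14 only; nothing of it stays in 15)
Why: 9-BBN adds anti-Markovnikov to the C8′=C9′ vinyl group of 13, the only C=C or C=O in the molecule because C1=O is stored as the glycol and C2=C3 as the C3–O bond of the dioxolane ring, while the two tertiary OH groups react with 9-BBN far more slowly, so borane 14 should form cleanly. After activation of boron by K3PO4·H2O, Pd(0)(PCy3)2 inserts into the C–Br bond of 5 by an SN2-type two-electron oxidative addition, the C9′ alkyl group passes from the borate to palladium, and reductive elimination forms the C9′–C10′ bond. The closest known reaction type is the room-temperature B-alkyl Suzuki–Miyaura coupling of unactivated primary alkyl bromides bearing β-hydrogens with alkyl-9-BBN reagents under Pd/trialkylphosphine catalysis. No ring is closed and no stereocentre is made, and C1, C3, C4, C5 and the E alkene lie at least four atoms from the reacting carbons and are not touched. Cross-coupling must outrun β-hydride elimination, which the bulky electron-rich PCy3 secures by keeping the alkylpalladium bromide bis-ligated, and the hex-5-enyl-type electrophile 5 must not cyclise, which the non-radical palladium pathway and the poor binding of a 1,2-disubstituted alkene secure (a single-electron nickel catalyst would invite 5-exo closure). Bromide 5 is added only after the B–H has been consumed by the vinyl group and the hydrated base, so C14′=C15′ never meets a hydroborating agent, and the boron helper is put on and lost in the same flask.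

**Step 10**
Reactants: 15 coupled TBS ether
Product: 16 (1S,3R,4R,5S)-1-(hydroxymethyl)-3,4-O-isopropylidene-5-[(E)-heptadec-14-enyl]cyclohexane-1,3,4,5-tetraol
Conditions: TBAF, THF, 0 °C to rt
Reagents that add atoms: none
Why: Fluoride cleaves the Si–O bond selectively, and the acetonide, the tertiary alcohols and the alkene are inert.

**Step 11**
Reactants: 16 glycol
Product: 17 (3R,4R,5S)-5-hydroxy-3,4-(isopropylidenedioxy)-5-[(E)-heptadec-14-enyl]cyclohexanone
Conditions: NaIO4, THF–H2O (pH 7 buffer), 0 °C to rt
Reagents that add atoms: none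
Why: In this Malaprade cleavage only C1(OH)–CH2OH is a free 1,2-diol (C4–O is tied up in the dioxolane, so the C4/C5 pair cannot form a cyclic periodate), and periodate does not attack the isolated alkene.

**Step 12**
Reactants: 17 β-alkoxy ketone
Product: 19 (4R,5S)-4,5-dihydroxy-5-[(E)-heptadec-14-enyl]cyclohex-2-enone (target), via C4-O-hemiketal enone 18 (not isolated)
Conditions: DBU (0.3 equiv), CH2Cl2, −20 to 0 °C; short silica pad
Reagents that add atoms: none
Why: In this E1cB opening of a β,γ-isopropylidenedioxy ketone, enolisation toward C2 expels the axial C3–O of the cis-fused dioxolane and hemiketal 18 loses acetone to free C4–OH, whereas the C6 enolate faces only the much poorer hydroxide leaving group at C5 and should revert, so C4 and C5 stay untouched.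

**Compound list**
1 | hex-5-yn-1-ol | C#CCCCCO | starting material
2 | dilithio hex-5-yn-1-olate | [Li]C#CCCCCO[Li] | intermediate
3 | oct-5-yn-1-ol | CCC#CCCCCO | intermediate
4 | (E)-oct-5-en-1-ol | CC/C=C/CCCCO | intermediate
5 | (E)-8-bromooct-3-ene | CC/C=C/CCCCBr | intermediate
6 | (−)-quinic acid | OC(=O)[C@]1(O)C[C@@H](O)[C@@H](O)[C@H](O)C1 | starting material
7 | 3,4-O-isopropylidene-1,5-quinide | O[C@@]12C[C@H]3OC(C)(C)O[C@H]3[C@@H](C1)OC2=O | intermediate
8 | 1-(hydroxymethyl)-3,4-O-isopropylidenecyclohexane-1,3,4,5-tetraol | OC[C@]1(O)C[C@H]2OC(C)(C)O[C@H]2[C@H](O)C1 | intermediate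
9 | primary TBS ether of 8 | CC(C)(C)[Si](C)(C)OC[C@]1(O)C[C@H]2OC(C)(C)O[C@H]2[C@H](O)C1 | intermediate
10 | C5 ketone | CC(C)(C)[Si](C)(C)OC[C@]1(O)C[C@H]2OC(C)(C)O[C@H]2C(=O)C1 | intermediate
11 | 9-bromonon-1-ene | C=CCCCCCCCBr | starting material
12 | non-8-enylmagnesium bromide | C=CCCCCCCC[Mg]Br | intermediate
13 | C5 non-8-enyl tertiary alcohol | CC(C)(C)[Si](C)(C)OC[C@]1(O)C[C@H]2OC(C)(C)O[C@H]2[C@](O)(CCCCCCCC=C)C1 | intermediate
14 | B-alkyl-9-BBN borane from 13 | CC(C)(C)[Si](C)(C)OC[C@]1(O)C[C@H]2OC(C)(C)O[C@H]2[C@](O)(CCCCCCCCCB3C4CCCC3CCC4)C1 | intermediate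
15 | coupled (E)-heptadec-14-enyl TBS ether | CC(C)(C)[Si](C)(C)OC[C@]1(O)C[C@H]2OC(C)(C)O[C@H]2[C@](O)(CCCCCCCCCCCCC/C=C/CC)C1 | intermediate
16 | C1 glycol | OC[C@]1(O)C[C@H]2OC(C)(C)O[C@H]2[C@](O)(CCCCCCCCCCCCC/C=C/CC)C1 | intermediate
17 | C1 ketone with C3/C4 acetonide | O=C1C[C@H]2OC(C)(C)O[C@H]2[C@](O)(CCCCCCCCCCCCC/C=C/CC)C1 | intermediate
18 | C4-O-(2-hydroxyprop-2-yl) enone | CC/C=C/CCCCCCCCCCCCC[C@]1(O)CC(=O)C=C[C@H]1OC(C)(C)O | intermediate
19 | (4R,5S)-4,5-dihydroxy-5-[(E)-heptadec-14-enyl]cyclohex-2-enone | CC/C=C/CCCCCCCCCCCCC[C@]1(O)CC(=O)C=C[C@H]1O | target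

**Total step count:** 12. **Longest linear sequence:** 9 (steps 4–12, from 6).

**Steps most likely to fail**

1. Step 9.
 - Risk: β-hydride elimination from the alkylpalladium intermediate may compete with the cross-coupling. Palladium hydride could also migrate the C14′=C15′ alkene, the alkylpalladium could insert into that alkene, or the borane could protodeboronate.
 - Fallback: it sets out from 13 and returns at 15, with reversed polarity and copper in place of palladium. Hydroboration of 13 (through 14) followed by NaBO3 oxidation should give the 9-hydroxynonyl alcohol F1. TsCl/pyridine at 0 °C should sulfonylate only the primary OH to give the tosylate F2. (E)-Oct-5-enylmagnesium bromide F3 is made from 5 and Mg and used in excess, because each tertiary OH consumes one equivalent. It should displace the tosylate under Li2CuCl4 catalysis in THF at −30 to 0 °C, forming the same C9′–C10′ bond and giving 15.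

2. Step 8.
 - Risk: the C1 alkoxide may deliver the nucleophile to the β face and erode facial selectivity. Enolisation or retro-aldol opening of the C1 aldolate may consume the ketone.
 - Fallback: it sets out from 10 and returns at 13, and replaces the basic carbanion by a weakly basic ylide. Corey–Chaykovsky reaction of 10 with dimethylsulfoxonium methylide (Me3S(O)I, NaH, DMSO–THF, rt) adds reversibly and should place the new CH2 equatorial on the α face and the oxygen axial on the β face, giving the spiro-epoxide F4. Oct-7-enylmagnesium bromide F5 (from commercial 8-bromooct-1-ene and Mg, 3 equiv) with catalytic CuI in THF at −30 to 0 °C should then open the epoxide at its CH2 terminus to give 13.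

3. Step 12.
 - Risk: loss of the C5 hydroxyl may compete with the desired elimination. Over-elimination with aromatisation to the hydroquinone, retro-aldol ring opening, or base-induced isomerisation of the γ-hydroxy enone may also occur.
 - Fallback: it sets out from 17 and returns at 19, and gives C3 a discrete, much better leaving group so that a weak amine base suffices. Mild hydrolysis (80% aq AcOH, rt) should give the trihydroxy ketone F6. Ac2O, i-Pr2NEt and catalytic DMAP in CH2Cl2 at 0 °C should acylate the two secondary alcohols to the 3,4-diacetate F7. F7 should lose the C3 acetate in the same flask to give the 4-O-acetyl enone F8. Lipase-mediated hydrolysis in pH 7 buffer/t-BuOMe should then free C4–OH and give 19.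

**Further compounds**
F1 | step 9 | 9-hydroxynonyl alcohol from 13 | CC(C)(C)[Si](C)(C)OC[C@]1(O)C[C@H]2OC(C)(C)O[C@H]2[C@](O)(CCCCCCCCCO)C1
F2 | step 9 | tosylate of F1 | CC(C)(C)[Si](C)(C)OC[C@]1(O)C[C@H]2OC(C)(C)O[C@H]2[C@](O)(CCCCCCCCCOS(=O)(=O)c3ccc(C)cc3)C1
F3 | step 9 | (E)-oct-5-enylmagnesium bromide | CC/C=C/CCCC[Mg]Br
F4 | step 8 | C5 spiro-epoxide (O β, CH2 α) | CC(C)(C)[Si](C)(C)OC[C@]1(O)C[C@H]2OC(C)(C)O[C@H]2[C@]3(CO3)C1
F5 | step 8 | oct-7-enylmagnesium bromide | C=CCCCCCC[Mg]Br
F6 | step 12 | (3R,4R,5S)-3,4,5-trihydroxy-5-[(E)-heptadec-14-enyl]cyclohexanone | O=C1C[C@@H](O)[C@@H](O)[C@](O)(CCCCCCCCCCCCC/C=C/CC)C1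
F7 | step 12 | 3,4-diacetate of F6 | O=C1C[C@@H](OC(C)=O)[C@@H](OC(C)=O)[C@](O)(CCCCCCCCCCCCC/C=C/CC)C1
F8 | step 12 | 4-O-acetyl enone (4-acetate of 19) | CC/C=C/CCCCCCCCCCCCC[C@]1(O)CC(=O)C=C[C@H]1OC(C)=O
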